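**Retrosynthetic overview**

1. The last step is hydrogenolysis of an octa-O-benzyl ether. Before it, ring C of the lower (gallocatechin-type) unit is cut at two bonds, C4–C4a and O1–C8a, giving an aryl iodide and a 3-bromo-1-ol that one palladium/norbornene annulation joins.
2. Enabling feature: in lower ring A, C8a lies between C8 (bearing the upper flavan-4-yl group) and C4a (bearing hydrogen). With iodine on C8a this is the one-blocked-ortho, one-free-ortho pattern needed for norbornene-relayed ortho-alkylation and ipso-etherification, and it leaves no choice of site.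
3. The aryl iodide comes from Friedel–Crafts union of a (2S)-flavan-4-ol with 1,3-bis(benzyloxy)-5-iodobenzene, which sets the 2,4-trans C4 centre; the flavan C2 centre comes from asymmetric conjugate addition of an arylboronic acid to a chromone.
4. The bromo alcohol carries both lower-unit stereocentres: Sharpless epoxidation of a cinnamyl alcohol and benzylic opening with inversion give the anti (erythro) pattern, which maps onto the 2,3-trans ring because no bond to C2 or C3 is broken afterwards.
5. Ring order: upper ring C first (already present in the chromone), all rings A and B bought as arenes, lower ring C last, in the key step.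

Key step: step 13

Assumption: in step 2 the (R)-enantiomer of t-BuPyOx is taken to give the (2S)-flavanone, by analogy with the facial preference of this ligand class on cyclic enones; compounds 1, 3, 6 and 9 are taken as commercial.

**Route**

Step 1
Reactants: 1 7-hydroxy-4H-chromen-4-one
Product: 2 7-(benzyloxy)-4H-chromen-4-one
Conditions: BnBr, K2CO3, DMF, 25 °C
Reagents that add atoms: benzyl bromide, BrCc1ccccc1
Why: Williamson ether synthesis, the phenoxide displacing bromide from benzyl bromide; no stereocentre is involved.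

Step 2
Reactants: 2 7-(benzyloxy)-4H-chromen-4-one; 3 [4-(benzyloxy)phenyl]boronic acid
Product: 4 (2S)-7-(benzyloxy)-2-[4-(benzyloxy)phenyl]-2,3-dihydro-4H-chromen-4-one
Conditions: Pd(OCOCF3)2 (5 mol %), (R)-t-BuPyOx (6 mol %), NH4PF6 (30 mol %), H2O (5 equiv), ClCH2CH2Cl, 60 °C
Reagents that add atoms: none
Why: Palladium-catalysed asymmetric conjugate addition of an arylboronic acid to a chromone, in which the aryl group passes from a cationic divalent arylpalladium complex to C2 and the pyridine–oxazoline ligand fixes the face so that C2 should be S.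

Step 3
Reactants: 4 (2S)-7-(benzyloxy)-2-[4-(benzyloxy)phenyl]-2,3-dihydro-4H-chromen-4-one
Product: 5 (2S,4S)-7-(benzyloxy)-2-[4-(benzyloxy)phenyl]chroman-4-ol (2,4-cis)
Conditions: NaBH4, THF/MeOH, 0 °C
Reagents that add atoms: none
Why: Borohydride reduction of the aryl ketone, hydride adding trans to the equatorial 2-aryl group to give the 2,4-cis alcohol (4S), a centre that is erased again in step 5.

Step 4
Reactants: 6 5-iodobenzene-1,3-diol
Product: 7 1,3-bis(benzyloxy)-5-iodobenzene
Conditions: BnBr, K2CO3, DMF, 50 °C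
Reagents that add atoms: benzyl bromide, BrCc1ccccc1
Why: Twofold Williamson ether synthesis on the resorcinol; the aryl iodide is inert and no stereocentre is involved.

Step 5
Reactants: 5 (2S,4S)-7-(benzyloxy)-2-[4-(benzyloxy)phenyl]chroman-4-ol; 7 1,3-bis(benzyloxy)-5-iodobenzene
Product: 8 (2S,4R)-7-(benzyloxy)-2-[4-(benzyloxy)phenyl]-4-[2,4-bis(benzyloxy)-6-iodophenyl]chromane (2,4-trans)
Conditions: BF3·OEt2 (0.3 equiv), CH2Cl2, −40 to 0 °C, 5 added slowly to 7 (6 equiv, excess recovered)
Reagents that add atoms: none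
Why: Friedel–Crafts alkylation in which BF3 ionises the benzylic alcohol to the C4 cation (stabilised by O1 and the 7-benzyloxy group), which attacks 7 at the carbon para to one ether and ortho to iodine (the carbon between the two ethers is shielded), quasi-axial attack anti to the equatorial C2 aryl group setting C4 as R.

Step 6
Reactants: 9 3,4,5-tris(benzyloxy)benzaldehyde
Product: 10 ethyl (2E)-3-[3,4,5-tris(benzyloxy)phenyl]prop-2-enoate
Conditions: (EtO)2P(O)CH2CO2Et, NaH, THF, 0 to 25 °C
Reagents that add atoms: triethyl phosphonoacetate, CCOC(=O)CP(=O)(OCC)OCC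
Why: Horner–Wadsworth–Emmons olefination of an aromatic aldehyde with a stabilised phosphonate anion, which should give the E-alkene.

Step 7
Reactants: 10 ethyl (2E)-3-[3,4,5-tris(benzyloxy)phenyl]prop-2-enoate
Product: 11 (2E)-3-[3,4,5-tris(benzyloxy)phenyl]prop-2-en-1-ol
Conditions: i-Bu2AlH (2.2 equiv), CH2Cl2, −78 °C
Reagents that add atoms: none
Why: 1,2-Reduction of the conjugated ester to the allylic alcohol by i-Bu2AlH, leaving the alkene geometry untouched.

Step 8
Reactants: 11 (2E)-3-[3,4,5-tris(benzyloxy)phenyl]prop-2-en-1-ol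
Product: 12 [(2S,3S)-3-[3,4,5-tris(benzyloxy)phenyl]oxiran-2-yl]methanol
Conditions: Ti(OiPr)4 (10 mol %), L-(+)-diisopropyl tartrate (12 mol %), t-BuOOH, 4 Å molecular sieves, CH2Cl2, −20 °C
Reagents that add atoms: tert-butyl hydroperoxide, CC(C)(C)OO
Why: Sharpless asymmetric epoxidation of an E-allylic alcohol, the L-(+)-tartrate–titanium complex delivering oxygen to the alkene face that gives the (2S,3S)-trans-epoxide.

Step 9
Reactants: 12 [(2S,3S)-3-[3,4,5-tris(benzyloxy)phenyl]oxiran-2-yl]methanol
Product: 13 (1R,2S)-2,3-dihydroxy-1-[3,4,5-tris(benzyloxy)phenyl]propyl benzoate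
Conditions: Ti(OiPr)4 (1.5 equiv), PhCO2H (1.2 equiv), CH2Cl2, 25 °C
Reagents that add atoms: benzoic acid, OC(=O)c1ccccc1
Why: Titanium-mediated regioselective opening of a 2,3-epoxy alcohol, benzoate attacking the benzylic C3 with inversion (SN2-type, the epoxy alkoxide being bound to titanium), which turns the trans-epoxide into the anti (erythro) dioxygen pattern with the benzylic carbon R.

Step 10
Reactants: 13 (1R,2S)-2,3-dihydroxy-1-[3,4,5-tris(benzyloxy)phenyl]propyl benzoate
Product: 14 (1R,2R)-3-bromo-2-hydroxy-1-[3,4,5-tris(benzyloxy)phenyl]propyl benzoate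
Conditions: CBr4, PPh3, pyridine, 0 to 25 °C
Reagents that add atoms: carbon tetrabromide, BrC(Br)(Br)Br
Why: Appel bromination, selective for the primary hydroxyl over the hindered secondary one; no stereocentre is touched (the descriptor at C2 changes only through the priority of CH2Br).

Step 11
Reactants: 14 (1R,2R)-3-bromo-2-hydroxy-1-[3,4,5-tris(benzyloxy)phenyl]propyl benzoate
Product: 15 (1R,2R)-2-(benzyloxy)-3-bromo-1-[3,4,5-tris(benzyloxy)phenyl]propyl benzoate
Conditions: BnOC(=NH)CCl3, TfOH (5 mol %), CH2Cl2/cyclohexane, 0 °C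
Reagents that add atoms: benzyl 2,2,2-trichloroacetimidate, ClC(Cl)(Cl)C(=N)OCc1ccccc1
Why: Acid-catalysed O-benzylation with a trichloroacetimidate, chosen because base would close the bromohydrin to an epoxide or move the benzoate.

Step 12
Reactants: 15 (1R,2R)-2-(benzyloxy)-3-bromo-1-[3,4,5-tris(benzyloxy)phenyl]propyl benzoate
Product: 16 (1R,2R)-2-(benzyloxy)-3-bromo-1-[3,4,5-tris(benzyloxy)phenyl]propan-1-ol
Conditions: i-Bu2AlH (2.5 equiv), CH2Cl2, −78 °C
Reagents that add atoms: none
Why: Reductive cleavage of the benzoate ester by i-Bu2AlH at low temperature, under which the primary bromide and the benzyl ethers are inert and no alkoxide is warmed in the presence of the bromide.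

Step 13
Reactants: 8 (2S,4R)-7-(benzyloxy)-2-[4-(benzyloxy)phenyl]-4-[2,4-bis(benzyloxy)-6-iodophenyl]chromane; 16 (1R,2R)-2-(benzyloxy)-3-bromo-1-[3,4,5-tris(benzyloxy)phenyl]propan-1-ol
Product: 17 (2R,3S)-3,5,7-tris(benzyloxy)-8-[(2S,4R)-7-(benzyloxy)-2-[4-(benzyloxy)phenyl]chroman-4-yl]-2-[3,4,5-tris(benzyloxy)phenyl]chromane
Conditions: Pd(OAc)2 (10 mol %), RuPhos (20 mol %), norbornene (1 equiv), Cs2CO3 (3 equiv), 16 (1.5 equiv), 1,4-dioxane, 100 °C
Reagents that add atoms: none
Why: Proposed new method: zerovalent palladium inserts into the C8a–I bond of 8, norbornene carbopalladation and C–H palladation at C4a give the aryl–norbornyl palladacycle, the primary C–Br bond of 16 adds to it to give a tetravalent palladium species, and C(sp2)–C(sp3) reductive elimination forms C4–C4a; β-carbon elimination then expels norbornene and the divalent arylpalladium species at C8a binds the benzylic alkoxide and forms O1–C8a by C–O reductive elimination. The closest known reaction types are the palladium/norbornene (Catellani-type) ortho-alkylation of aryl iodides with alkyl bromides, its annulative forms with epoxides (2,3-dihydrobenzofurans by ipso C–O coupling) and with bromoalkylamines (indolines and tetrahydroquinolines by ipso C–N coupling), and the palladium-catalysed intramolecular etherification of aryl halides with secondary alcohols; the six-membered C–O closure after alkylation by a 3-bromo-1-ol is the untested part. Ring C of the lower unit closes in a [3+3] annulative sense, first the intermolecular C–C bond and then the intramolecular C–O bond through a seven-membered aryl–palladium–alkoxide chelate. No stereocentre is made: C2 (R) and C3 (S) are carried in from 16 with retention because neither of their C–O bonds is touched, so the anti pattern of 16 becomes the 2,3-trans ring. The step needs site selectivity, which the substrate secures because C8a–I has only one ortho hydrogen (on C4a; C8 carries the flavan-4-yl group, which also drives the norbornene extrusion), and it needs alkylation before etherification, which follows from the reactivity of the palladacycle toward primary bromides. It also needs C–O reductive elimination to outrun β-hydride loss from the secondary alkoxide, for which the bulky electron-rich RuPhos and the doubly ortho-substituted aryl group are chosen, while the benzyl ether on O3 removes the only other oxygen that could close a five-membered ring.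

Step 14
Reactants: 17 (2R,3S)-3,5,7-tris(benzyloxy)-8-[(2S,4R)-7-(benzyloxy)-2-[4-(benzyloxy)phenyl]chroman-4-yl]-2-[3,4,5-tris(benzyloxy)phenyl]chromane
Product: 18 (2R,3S)-8-[(2S,4R)-7-hydroxy-2-(4-hydroxyphenyl)chroman-4-yl]-2-(3,4,5-trihydroxyphenyl)chromane-3,5,7-triol
Conditions: H2 (1 atm), Pd(OH)2 on carbon, THF/MeOH, 25 °C
Reagents that add atoms: none
Why: Hydrogenolysis of the eight benzyl ethers under neutral conditions, which should leave the cyclic benzylic C2–O bonds, the C4–C8 bond and all four stereocentres intact.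

**Compound list**

1 | 7-hydroxy-4H-chromen-4-one | O=c1ccoc2cc(O)ccc12 | starting material
2 | 7-(benzyloxy)-4H-chromen-4-one | O=c1ccoc2cc(OCc3ccccc3)ccc12 | intermediate
3 | [4-(benzyloxy)phenyl]boronic acid | OB(O)c1ccc(OCc2ccccc2)cc1 | starting material
4 | (2S)-7-(benzyloxy)-2-[4-(benzyloxy)phenyl]-2,3-dihydro-4H-chromen-4-one | O=C1C[C@@H](c2ccc(OCc3ccccc3)cc2)Oc2cc(OCc3ccccc3)ccc12 | intermediate
5 | (2S,4S)-7-(benzyloxy)-2-[4-(benzyloxy)phenyl]chroman-4-ol | O[C@H]1C[C@@H](c2ccc(OCc3ccccc3)cc2)Oc2cc(OCc3ccccc3)ccc21 | intermediate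
6 | 5-iodobenzene-1,3-diol | Oc1cc(O)cc(I)c1 | starting material
7 | 1,3-bis(benzyloxy)-5-iodobenzene | Ic1cc(OCc2ccccc2)cc(OCc2ccccc2)c1 | intermediate
8 | (2S,4R)-7-(benzyloxy)-2-[4-(benzyloxy)phenyl]-4-[2,4-bis(benzyloxy)-6-iodophenyl]chromane | C(c1ccccc1)Oc1ccc([C@@H]2C[C@@H](c3c(OCc4ccccc4)cc(OCc4ccccc4)cc3I)c3ccc(OCc4ccccc4)cc3O2)cc1 | intermediate
9 | 3,4,5-tris(benzyloxy)benzaldehyde | O=Cc1cc(OCc2ccccc2)c(OCc2ccccc2)c(OCc2ccccc2)c1 | starting material
10 | ethyl (2E)-3-[3,4,5-tris(benzyloxy)phenyl]prop-2-enoate | CCOC(=O)/C=C/c1cc(OCc2ccccc2)c(OCc2ccccc2)c(OCc2ccccc2)c1 | intermediate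
11 | (2E)-3-[3,4,5-tris(benzyloxy)phenyl]prop-2-en-1-ol | OC/C=C/c1cc(OCc2ccccc2)c(OCc2ccccc2)c(OCc2ccccc2)c1 | intermediate
12 | [(2S,3S)-3-[3,4,5-tris(benzyloxy)phenyl]oxiran-2-yl]methanol | O1[C@@H](c2cc(OCc3ccccc3)c(OCc3ccccc3)c(OCc3ccccc3)c2)[C@@H]1CO | intermediate
13 | (1R,2S)-2,3-dihydroxy-1-[3,4,5-tris(benzyloxy)phenyl]propyl benzoate | O=C(O[C@H](c1cc(OCc2ccccc2)c(OCc2ccccc2)c(OCc2ccccc2)c1)[C@@H](O)CO)c1ccccc1 | intermediate
14 | (1R,2R)-3-bromo-2-hydroxy-1-[3,4,5-tris(benzyloxy)phenyl]propyl benzoate | O=C(O[C@H](c1cc(OCc2ccccc2)c(OCc2ccccc2)c(OCc2ccccc2)c1)[C@@H](O)CBr)c1ccccc1 | intermediate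
15 | (1R,2R)-2-(benzyloxy)-3-bromo-1-[3,4,5-tris(benzyloxy)phenyl]propyl benzoate | O=C(O[C@H](c1cc(OCc2ccccc2)c(OCc2ccccc2)c(OCc2ccccc2)c1)[C@@H](OCc1ccccc1)CBr)c1ccccc1 | intermediate
16 | (1R,2R)-2-(benzyloxy)-3-bromo-1-[3,4,5-tris(benzyloxy)phenyl]propan-1-ol | O[C@H](c1cc(OCc2ccccc2)c(OCc2ccccc2)c(OCc2ccccc2)c1)[C@@H](OCc1ccccc1)CBr | intermediate
17 | (2R,3S)-3,5,7-tris(benzyloxy)-8-[(2S,4R)-7-(benzyloxy)-2-[4-(benzyloxy)phenyl]chroman-4-yl]-2-[3,4,5-tris(benzyloxy)phenyl]chromane | C(c1ccccc1)Oc1ccc([C@@H]2C[C@@H](c3c(OCc4ccccc4)cc(OCc4ccccc4)c4c3O[C@H](c3cc(OCc5ccccc5)c(OCc5ccccc5)c(OCc5ccccc5)c3)[C@@H](OCc3ccccc3)C4)c3ccc(OCc4ccccc4)cc3O2)cc1 | intermediate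
18 | (2R,3S)-8-[(2S,4R)-7-hydroxy-2-(4-hydroxyphenyl)chroman-4-yl]-2-(3,4,5-trihydroxyphenyl)chromane-3,5,7-triol | Oc1ccc([C@@H]2C[C@@H](c3c(O)cc(O)c4c3O[C@H](c3cc(O)c(O)c(O)c3)[C@@H](O)C4)c3ccc(O)cc3O2)cc1 | target

**Step count and risks**

Total step count: 14. Longest linear sequence: 9 steps (9 to 18 through steps 6 to 14).

Steps most likely to fail:

Step 13 (Proposed new method). What may go wrong: β-hydride elimination from the secondary palladium alkoxide, so that the arene is reduced and no C–O bond forms; slow C–H palladation at C4a, which is flanked by the C5 benzyloxy group, so that the palladacycle is diverted into norbornene-containing by-products; or base-induced loss of HBr from 16. The fallback uses known chemistry, takes the lower unit from the chiral pool and makes the C4–C8 bond last; it sets out from 5 and comes back to the route at 18. Commercial (+)-gallocatechin F1 would be benzylated on its five phenolic oxygens (BnBr, K2CO3, DMF) to give 5,7,3',4',5'-penta-O-benzyl-(+)-gallocatechin F2. Compound 5 would then be ionised with BF3·OEt2 in CH2Cl2 at −78 to −20 °C in the presence of an excess of F2; Friedel–Crafts attack by C8 of its phloroglucinol-type ring A (far more nucleophilic than ring A of 5), trans to the C2 aryl group of the cation, should give the hepta-O-benzyl dimer with a free 3-hydroxyl F3. Hydrogenolysis (H2, Pd(OH)2 on carbon) would then give 18.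

Step 5. What may go wrong: self-alkylation of 5 at C6 of its own ring A, because the iodoarene is only a moderate nucleophile; attack at the carbon between the two ether groups; and poor facial selectivity at C4. The fallback changes the nucleophile to a phloroglucinol-type phenol and installs iodine afterwards; it sets out from 5 and comes back at 8. Commercial 3,5-bis(benzyloxy)phenol F4 (3 equiv) would be alkylated by 5 under BF3·OEt2 ortho to its free hydroxyl to give 3,5-bis(benzyloxy)-2-[(2S,4R)-7-(benzyloxy)-2-[4-(benzyloxy)phenyl]chroman-4-yl]phenol F5. Triflation (Tf2O, pyridine, CH2Cl2, 0 °C) would give the aryl triflate F6, palladium-catalysed stannylation (Me3SnSnMe3, Pd(PPh3)4, LiCl, 1,4-dioxane, 100 °C) the arylstannane F7, and iododestannylation (I2, CH2Cl2, 0 °C) the iodide 8.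

Step 2. What may go wrong: protodeboronation of the electron-rich boronic acid, slow addition to the electron-rich chromone, and insufficient facial control by the ligand. The fallback sets the C2 centre by kinetic resolution during the reduction; it sets out from 2 (with 3) and comes back at 5. Non-asymmetric conjugate addition (Pd(OCOCF3)2, 2,2'-bipyridine, aqueous AcOH, 60 °C) would give the racemic flavanone F8. Asymmetric transfer hydrogenation with RuCl(p-cymene)[(S,S)-TsDPEN] in HCO2H/Et3N should then reduce the (2S) enantiomer, the one that can take hydride trans to its 2-aryl group on the face the catalyst prefers, to the cis alcohol 5 and leave the (2R) ketone behind for separation.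

**Further compounds**

F1 | step 13 | (+)-gallocatechin, (2R,3S)-2-(3,4,5-trihydroxyphenyl)chromane-3,5,7-triol (commercial) | Oc1cc(O)c2c(c1)O[C@H](c1cc(O)c(O)c(O)c1)[C@@H](O)C2
F2 | step 13 | (2R,3S)-5,7-bis(benzyloxy)-2-[3,4,5-tris(benzyloxy)phenyl]chroman-3-ol | C(c1ccccc1)Oc1cc(OCc3ccccc3)c2c(c1)O[C@H](c1cc(OCc3ccccc3)c(OCc3ccccc3)c(OCc3ccccc3)c1)[C@@H](O)C2
F3 | step 13 | (2R,3S)-5,7-bis(benzyloxy)-8-[(2S,4R)-7-(benzyloxy)-2-[4-(benzyloxy)phenyl]chroman-4-yl]-2-[3,4,5-tris(benzyloxy)phenyl]chroman-3-ol | C(c1ccccc1)Oc1ccc([C@@H]2C[C@@H](c3c(OCc4ccccc4)cc(OCc4ccccc4)c4c3O[C@H](c3cc(OCc5ccccc5)c(OCc5ccccc5)c(OCc5ccccc5)c3)[C@@H](O)C4)c3ccc(OCc4ccccc4)cc3O2)cc1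
F4 | step 5 | 3,5-bis(benzyloxy)phenol (commercial) | Oc1cc(OCc2ccccc2)cc(OCc2ccccc2)c1
F5 | step 5 | 3,5-bis(benzyloxy)-2-[(2S,4R)-7-(benzyloxy)-2-[4-(benzyloxy)phenyl]chroman-4-yl]phenol | C(c1ccccc1)Oc1ccc([C@@H]2C[C@@H](c3c(OCc4ccccc4)cc(OCc4ccccc4)cc3O)c3ccc(OCc4ccccc4)cc3O2)cc1
F6 | step 5 | 3,5-bis(benzyloxy)-2-[(2S,4R)-7-(benzyloxy)-2-[4-(benzyloxy)phenyl]chroman-4-yl]phenyl trifluoromethanesulfonate | C(c1ccccc1)Oc1ccc([C@@H]2C[C@@H](c3c(OCc4ccccc4)cc(OCc4ccccc4)cc3OS(=O)(=O)C(F)(F)F)c3ccc(OCc4ccccc4)cc3O2)cc1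
F7 | step 5 | [3,5-bis(benzyloxy)-2-[(2S,4R)-7-(benzyloxy)-2-[4-(benzyloxy)phenyl]chroman-4-yl]phenyl]trimethylstannane | C(c1ccccc1)Oc1ccc([C@@H]2C[C@@H](c3c(OCc4ccccc4)cc(OCc4ccccc4)cc3[Sn](C)(C)C)c3ccc(OCc4ccccc4)cc3O2)cc1
F8 | step 2 | racemic 7-(benzyloxy)-2-[4-(benzyloxy)phenyl]-2,3-dihydro-4H-chromen-4-one | O=C1CC(c2ccc(OCc3ccccc3)cc2)Oc2cc(OCc3ccccc3)ccc12
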